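**Retrosynthetic overview**
1. The target acid comes from its methyl ester; the carboxyl carbon is bought with the arene (methyl orsellinate) and unmasked last.
2. Key disconnection: the O1–C2 bond of the chroman. Ring and (R)-quaternary centre come from a racemic tertiary dienyl carbinol tethered to C-3 of the diphenol, closed by a chiral Brønsted acid through a pentadienyl cation.
3. The tertiary carbinol comes from an aryl butanone and (E)-4-methylpenta-1,3-dienyllithium, itself one step from prenal.
4. The aryl butanone comes from methyl orsellinate by two C-alkylations: Michael addition to methyl vinyl ketone at C-3, then prenylation at C-5, the last free ring carbon.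
5. Ring order: the benzene ring is bought; the dihydropyran ring is the only ring made (step 5).

The sense of induction of the chiral acid cannot be fixed on paper; the first run shows which enantiomer gives the (R)-chroman, and that is the one used.

**Step 1**
Reactants: 1 methyl 2,4-dihydroxy-6-methylbenzoate (methyl orsellinate); 2 but-3-en-2-one (methyl vinyl ketone)
Product: 3 methyl 2,4-dihydroxy-6-methyl-3-(3-oxobutyl)benzoate
Conditions: NaOH (2.2 equiv), H2O, 2 (1.2 equiv, slow addition), 0 °C to rt; then 1 M HCl to pH 4
Reagents that add atoms: none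
Why: Michael addition through carbon of the resorcinolate (phenoxide C-alkylation); C-3 is ortho to both oxygens and not shielded by the 6-methyl group, so the enone should be taken up there, while O-adducts revert under base.

**Step 2**
Reactants: 3 methyl 2,4-dihydroxy-6-methyl-3-(3-oxobutyl)benzoate; 4 1-bromo-3-methylbut-2-ene (prenyl bromide)
Product: 5 methyl 2,4-dihydroxy-6-methyl-5-(3-methylbut-2-en-1-yl)-3-(3-oxobutyl)benzoate
Conditions: NaH (1.05 equiv), toluene, 0 °C; then 4 (1.2 equiv), rt
Reagents that add atoms: none
Why: ortho-C-alkylation of a sodium phenoxide in a non-polar solvent (tight ion pair, the classical route to o-prenylphenols); the more acidic 4-OH is deprotonated and C-5 is the only unsubstituted ring carbon, so regiochemistry is forced.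

**Step 3**
Reactants: 6 3-methylbut-2-enal (prenal)
Product: 7 (1E)-1-iodo-4-methylpenta-1,3-diene
Conditions: CHI3 (2 equiv), CrCl2 (6 equiv), THF, 0 °C, dark
Reagents that add atoms: iodoform, IC(I)I
Why: Takai iodo-olefination; the gem-dichromium carbenoid adds to the aldehyde and eliminates to the (E)-alkenyl iodide with high E-selectivity.

**Step 4**
Reactants: 5 methyl 2,4-dihydroxy-6-methyl-5-(3-methylbut-2-en-1-yl)-3-(3-oxobutyl)benzoate; 7 (1E)-1-iodo-4-methylpenta-1,3-diene
Product: 9 racemic methyl 2,4-dihydroxy-3-[(4E)-3-hydroxy-3,7-dimethylocta-4,6-dien-1-yl]-6-methyl-5-(3-methylbut-2-en-1-yl)benzoate, via (1E)-4-methylpenta-1,3-dienyllithium 8 (not isolated)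
Conditions: 7 (3.3 equiv), t-BuLi (6.6 equiv), Et2O, −78 °C; then 5 in THF, −78 to −30 °C; aq. NH4Cl
Reagents that add atoms: none
Why: iodine–lithium exchange with retention of the (E)-geometry, then 1,2-addition of the alkenyllithium to the methyl ketone; two equivalents are spent on the phenols, whose lithium salts shield the hindered chelated ester, and the racemic carbinol centre is of no consequence because the next step passes through a planar cation.

**Step 5**
Reactants: 9 racemic methyl 2,4-dihydroxy-3-[(4E)-3-hydroxy-3,7-dimethylocta-4,6-dien-1-yl]-6-methyl-5-(3-methylbut-2-en-1-yl)benzoate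
Product: 11 methyl (2R)-5-hydroxy-2,7-dimethyl-8-(3-methylbut-2-en-1-yl)-2-[(1E)-4-methylpenta-1,3-dien-1-yl]-3,4-dihydro-2H-chromene-6-carboxylate, via pentadienyl cation 10 (not isolated)
Conditions: 3,3'-bis(2,4,6-triisopropylphenyl)-H8-BINOL N-triflylphosphoramide (5 mol%, the enantiomer that delivers the (R)-chroman), 5 Å MS, toluene, −60 °C
Reagents that add atoms: none
Why: Proposed new method: enantioconvergent dehydrative 6-exo cycloetherification, in which the chiral acid ionises either enantiomer of the tertiary dienyl carbinol to the same planar pentadienyl cation held as a contact ion pair with the chiral phosphoramide anion; the anion also hydrogen-bonds the free 4-OH (the 2-OH is tied to the ester carbonyl) and delivers it to one face of the C-3' terminus, so the C–O bond closes the six-membered ring (the other cation termini would need eight- or ten-membered rings) and sets the (R)-quaternary centre, while the low temperature keeps the (E)-geometry and leaves the less basic prenyl alkene untouched; the closest known reaction type is the chiral N-triflylphosphoramide-catalysed intramolecular allylic substitution of tertiary allylic alcohols by phenols that gives 2,2-disubstituted 2H-chromenes through chiral contact ion pairs.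

**Step 6**
Reactants: 11 methyl (2R)-5-hydroxy-2,7-dimethyl-8-(3-methylbut-2-en-1-yl)-2-[(1E)-4-methylpenta-1,3-dien-1-yl]-3,4-dihydro-2H-chromene-6-carboxylate
Product: 12 (2R)-5-hydroxy-2,7-dimethyl-8-(3-methylbut-2-en-1-yl)-2-[(1E)-4-methylpenta-1,3-dien-1-yl]-3,4-dihydro-2H-chromene-6-carboxylic acid (CNP0137659.1)
Conditions: KOH (15 equiv), MeOH/H2O 4:1, degassed, 65 °C; then cold 1 M HCl to pH 3–4, 0 °C
Reagents that add atoms: potassium hydroxide, [K+].[OH-]
Why: saponification (acyl–oxygen cleavage) of the hindered salicylate ester with hot excess hydroxide; diene, prenyl group and tertiary aryl ether are inert to base, cold brief acidification avoids decarboxylation and ether ionisation, and the stereocentre is not touched.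

**Compound list**
1 | methyl 2,4-dihydroxy-6-methylbenzoate (methyl orsellinate) | COC(=O)c1c(C)cc(O)cc1O | starting material
2 | but-3-en-2-one (methyl vinyl ketone) | CC(=O)C=C | starting material
3 | methyl 2,4-dihydroxy-6-methyl-3-(3-oxobutyl)benzoate | COC(=O)c1c(C)cc(O)c(CCC(C)=O)c1O | intermediate
4 | 1-bromo-3-methylbut-2-ene (prenyl bromide) | CC(C)=CCBr | starting material
5 | methyl 2,4-dihydroxy-6-methyl-5-(3-methylbut-2-en-1-yl)-3-(3-oxobutyl)benzoate | COC(=O)c1c(C)c(CC=C(C)C)c(O)c(CCC(C)=O)c1O | intermediate
6 | 3-methylbut-2-enal (prenal) | CC(C)=CC=O | starting material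
7 | (1E)-1-iodo-4-methylpenta-1,3-diene | CC(C)=C/C=C/I | intermediate
8 | (1E)-4-methylpenta-1,3-dienyllithium | [Li]/C=C/C=C(C)C | intermediate (not isolated)
9 | racemic methyl 2,4-dihydroxy-3-[(4E)-3-hydroxy-3,7-dimethylocta-4,6-dien-1-yl]-6-methyl-5-(3-methylbut-2-en-1-yl)benzoate | COC(=O)c1c(C)c(CC=C(C)C)c(O)c(CCC(C)(O)/C=C/C=C(C)C)c1O | intermediate
10 | pentadienyl cation formed from 9 by loss of water, paired with the chiral phosphoramide anion | COC(=O)c1c(C)c(CC=C(C)C)c(O)c(CC[C+](C)/C=C/C=C(C)C)c1O | intermediate (not isolated)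
11 | methyl (2R)-5-hydroxy-2,7-dimethyl-8-(3-methylbut-2-en-1-yl)-2-[(1E)-4-methylpenta-1,3-dien-1-yl]-3,4-dihydro-2H-chromene-6-carboxylate | CC(C)=C/C=C/[C@@]1(C)CCc2c(O)c(C(=O)OC)c(C)c(CC=C(C)C)c2O1 | intermediate
12 | (2R)-5-hydroxy-2,7-dimethyl-8-(3-methylbut-2-en-1-yl)-2-[(1E)-4-methylpenta-1,3-dien-1-yl]-3,4-dihydro-2H-chromene-6-carboxylic acid | CC(C)=C/C=C/[C@@]1(C)CCc2c(O)c(C(=O)O)c(C)c(CC=C(C)C)c2O1 | target

**Step count**
Total: 6 steps. Longest linear sequence: 5 steps (steps 1, 2, 4, 5, 6); step 3 is a one-step side branch.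

**Steps most likely to fail and fallbacks**

Step 1 (C-3 versus C-5 attack, polymerisation of the enone). The fallback sets out from 1 and returns at 3. Aminomethylation of 1 (Me2NH, aqueous CH2O, EtOH, rt), which is directed between the two oxygens by hydrogen bonding, gives methyl 3-[(dimethylamino)methyl]-2,4-dihydroxy-6-methylbenzoate F1. Heating F1 with tert-butyl acetoacetate in toluene expels the amine to give the transient o-quinone methide methyl 2-hydroxy-6-methyl-3-methylidene-4-oxocyclohexa-1,5-diene-1-carboxylate F2. F2 is trapped by the keto ester to give racemic tert-butyl 2-acetyl-3-[2,6-dihydroxy-3-(methoxycarbonyl)-4-methylphenyl]propanoate F3. TsOH (cat.) in wet toluene at 90 °C cleaves the tert-butyl ester and decarboxylates to 3.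

Step 2 (O-prenylation or attack at the substituted C-3 with dearomatisation). The fallback sets out from 3 and returns at 5. Iodination with N-iodosuccinimide (MeCN, 0 °C) at the only free ring carbon gives methyl 2,4-dihydroxy-5-iodo-6-methyl-3-(3-oxobutyl)benzoate F4. Stille coupling of F4 with tributyl(3-methylbut-2-en-1-yl)stannane (Pd(PPh3)4, DMF, 80 °C), which couples at the unsubstituted allyl terminus, gives 5.

Step 5 (the proposed new cyclisation). The risks are low enantioselectivity, E1 loss to trienes, closure through the 2-OH, and erosion of ee by re-ionisation of the product ether. The fallback uses known chemistry, sets out from 9 and returns at 11. Cyclisation with pyridinium p-toluenesulfonate (cat.) in CH2Cl2 at 0 °C gives racemic methyl 5-hydroxy-2,7-dimethyl-8-(3-methylbut-2-en-1-yl)-2-[(1E)-4-methylpenta-1,3-dien-1-yl]-3,4-dihydro-2H-chromene-6-carboxylate F5. Preparative chiral SFC on an amylose carbamate phase then separates 11 from methyl (2S)-5-hydroxy-2,7-dimethyl-8-(3-methylbut-2-en-1-yl)-2-[(1E)-4-methylpenta-1,3-dien-1-yl]-3,4-dihydro-2H-chromene-6-carboxylate F6, which is discarded.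

**Further compounds**
F1 | step 1 | methyl 3-[(dimethylamino)methyl]-2,4-dihydroxy-6-methylbenzoate | COC(=O)c1c(C)cc(O)c(CN(C)C)c1O
F2 | step 1 | methyl 2-hydroxy-6-methyl-3-methylidene-4-oxocyclohexa-1,5-diene-1-carboxylate (transient o-quinone methide) | COC(=O)C1=C(O)C(=C)C(=O)C=C1C
F3 | step 1 | racemic tert-butyl 2-acetyl-3-[2,6-dihydroxy-3-(methoxycarbonyl)-4-methylphenyl]propanoate | COC(=O)c1c(C)cc(O)c(CC(C(C)=O)C(=O)OC(C)(C)C)c1O
F4 | step 2 | methyl 2,4-dihydroxy-5-iodo-6-methyl-3-(3-oxobutyl)benzoate | COC(=O)c1c(C)c(I)c(O)c(CCC(C)=O)c1O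
F5 | step 5 | racemic methyl 5-hydroxy-2,7-dimethyl-8-(3-methylbut-2-en-1-yl)-2-[(1E)-4-methylpenta-1,3-dien-1-yl]-3,4-dihydro-2H-chromene-6-carboxylate | CC(C)=C/C=C/C1(C)CCc2c(O)c(C(=O)OC)c(C)c(CC=C(C)C)c2O1
F6 | step 5 | methyl (2S)-5-hydroxy-2,7-dimethyl-8-(3-methylbut-2-en-1-yl)-2-[(1E)-4-methylpenta-1,3-dien-1-yl]-3,4-dihydro-2H-chromene-6-carboxylate | CC(C)=C/C=C/[C@]1(C)CCc2c(O)c(C(=O)OC)c(C)c(CC=C(C)C)c2O1
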